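**Plan**
1. Cuts: (a) the four benzyl groups (three aryl ethers, one ester) come off last; (b) the bond from ring-B carbon C-1 to its ester carbonyl carbon, giving a B–C aryl iodide and the aryl formate of ring A; (c) the ester C–O bond between the ring-C acid and the ring-B C-4 oxygen.
2. Enabling feature: in the middle ring B, C-1 lies between C-2 (OH) and C-6 (CH3) and para to the C-4 oxygen. This is C-4 of orcinol, where electrophiles enter, so iodine can be placed exactly there. The carbonyl to be attached is an aryl ester of the ring-A 4-oxygen, so a formate of that phenol can hand CO and phenoxide together to an aryl-palladium.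
3. Forward: orsellinic acid gives the ring-C acid (2 steps) and the ring-A formate (4 steps); orcinol gives 4-iodoorcinol, then its monoester with the ring-C acid, then the benzyl ether. A Pd-catalysed aryloxycarbonylation joins the two halves without CO gas, and hydrogenolysis ends the route.
4. Stereochemistry: the target has no stereocentre, stereogenic axis or stereogenic double bond, so nothing has to be set.

Key step: step 10

Remark: the target is achiral, so the "single enantiomer" is the compound itself; orsellinic acid and orcinol are taken as commercial.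

Step 1
Reactants: 1 orsellinic acid (2,4-dihydroxy-6-methylbenzoic acid)
Product: 2 benzyl 2,4-bis(benzyloxy)-6-methylbenzoate
Conditions: BnBr (3.3 equiv), K2CO3, DMF, rt → 60 °C
Reagents that add atoms: benzyl bromide, BrCc1ccccc1
Why: Williamson-type benzylation (SN2 on benzyl bromide) in which carbonate in DMF alkylates the carboxylate and the 4-OH at room temperature and, on warming, also the 2-OH that is hydrogen-bonded to the ester carbonyl.

Step 2
Reactants: 2 benzyl 2,4-bis(benzyloxy)-6-methylbenzoate
Product: 3 2,4-bis(benzyloxy)-6-methylbenzoic acid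
Conditions: KOH, DMSO–H2O, 80 °C; then aq. HCl
Reagents that add atoms: potassium hydroxide (aqueous), [K+].[OH-]
Why: Saponification of the hindered benzyl ester with hydroxide in aqueous DMSO, to which the two aryl benzyl ethers are inert.

Step 3
Reactants: 4 orcinol (5-methylbenzene-1,3-diol)
Product: 5 4-iodo-5-methylbenzene-1,3-diol
Conditions: ICl (1.0 equiv), Et2O, −10 °C → rt
Reagents that add atoms: iodine monochloride, ClI
Why: Electrophilic aromatic iodination at C-4, which is ortho to one hydroxyl, para to the other and next to the methyl group and so the most nucleophilic ring carbon, whereas C-2 between the two hydroxyls is more crowded; one equivalent of ICl at low temperature should stop at the mono-iodide.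

Step 4
Reactants: 5 4-iodo-5-methylbenzene-1,3-diol; 3 2,4-bis(benzyloxy)-6-methylbenzoic acid
Product: 6 3-hydroxy-4-iodo-5-methylphenyl 2,4-bis(benzyloxy)-6-methylbenzoate
Conditions: DCC, DMAP (cat.), CH2Cl2, 0 °C → rt (5 in slight excess)
Reagents that add atoms: none
Why: Steglich esterification in which the acyl-pyridinium of the 2,6-disubstituted acid 3 is very sensitive to hindrance, so it should take the hydroxyl para to iodine (flanked by two ring hydrogens) rather than the hydroxyl next to iodine, and a second acylation should be slow.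

Step 5
Reactants: 6 3-hydroxy-4-iodo-5-methylphenyl 2,4-bis(benzyloxy)-6-methylbenzoate
Product: 7 3-(benzyloxy)-4-iodo-5-methylphenyl 2,4-bis(benzyloxy)-6-methylbenzoate
Conditions: BnBr, K2CO3, acetone, 50 °C
Reagents that add atoms: benzyl bromide, BrCc1ccccc1
Why: Williamson etherification of the remaining phenol; the aryl ester carbonyl is shielded by its 2-benzyloxy and 6-methyl groups and should survive carbonate in acetone.

Step 6
Reactants: 1 orsellinic acid
Product: 8 benzyl 2,4-dihydroxy-6-methylbenzoate
Conditions: BnBr (1.05 equiv), KHCO3, DMF, rt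
Reagents that add atoms: benzyl bromide, BrCc1ccccc1
Why: Chemoselective carboxylate alkylation, since hydrogen carbonate deprotonates only the carboxylic acid, so benzyl bromide should give the benzyl ester and leave both phenols free.

Step 7
Reactants: 8 benzyl 2,4-dihydroxy-6-methylbenzoate
Product: 10 benzyl 4-(allyloxy)-2-methoxy-6-methylbenzoate, via benzyl 4-(allyloxy)-2-hydroxy-6-methylbenzoate 9 (not isolated)
Conditions: K2CO3, acetone; allyl bromide (1.05 equiv), rt; then MeI (excess), reflux
Reagents that add atoms: allyl bromide, C=CCBr; iodomethane, CI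
Why: Two Williamson alkylations in one flask: with one equivalent of allyl bromide only the free 4-OH reacts because the 2-OH is held in a hydrogen bond to the ester carbonyl, and excess iodomethane at reflux then methylates that 2-OH.

Step 8
Reactants: 10 benzyl 4-(allyloxy)-2-methoxy-6-methylbenzoate
Product: 11 benzyl 4-hydroxy-2-methoxy-6-methylbenzoate
Conditions: Pd(PPh3)4 (cat.), morpholine, THF, rt
Reagents that add atoms: none
Why: Tsuji–Trost deallylation in which Pd(0) ionises the aryl allyl ether to a π-allyl complex that morpholine traps, leaving the benzyl ester and the methyl ether untouched.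

Step 9
Reactants: 11 benzyl 4-hydroxy-2-methoxy-6-methylbenzoate
Product: 12 benzyl 4-(formyloxy)-2-methoxy-6-methylbenzoate
Conditions: HCO2H/Ac2O (premixed, 50 °C), then 11, NaOAc (cat.), THF, 0 °C → rt
Reagents that add atoms: formic acid, O=CO, delivered as acetic formic anhydride, CC(=O)OC=O, made in the flask with acetic anhydride, CC(=O)OC(C)=O
Why: O-Formylation of the phenol by the mixed anhydride, which transfers its more electrophilic formyl group; the formate should be kept dry and used without chromatography because aryl formates hydrolyse easily.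

Step 10
Reactants: 7 3-(benzyloxy)-4-iodo-5-methylphenyl 2,4-bis(benzyloxy)-6-methylbenzoate; 12 benzyl 4-(formyloxy)-2-methoxy-6-methylbenzoate
Product: 14 benzyl 4-({2-(benzyloxy)-4-[(2,4-bis(benzyloxy)-6-methylbenzoyl)oxy]-6-methylbenzoyl}oxy)-2-methoxy-6-methylbenzoate, via benzyl 4-hydroxy-2-methoxy-6-methylbenzoate 11 (not isolated), via carbon monoxide 13 (not isolated)
Conditions: Pd(OAc)2 (cat.), Xantphos (cat.), Et3N (2 equiv), 12 (1.5 equiv), toluene, 80 °C, sealed tube
Reagents that add atoms: none
Why: Et3N splits formate 12 into phenoxide 11 and CO 13; Pd(0)/Xantphos adds oxidatively to the C–I bond of 7, CO inserts into the aryl–Pd bond (this creates the bond from ring-B C-1 to the ester carbon), and the acyl-palladium is captured by the phenoxide, which restores the O–C(=O) link and releases Pd(0) and Et3NH+ I−. The closest known reaction type is the Heck-type aryloxycarbonylation of aryl halides in its variant with aryl formates as carriers of CO and phenol, which is established for aryl iodides and bromides. No ring is closed and no stereocentre is formed. The site is fixed by the iodine, the only carbon–halogen bond; chemoselectivity rests on the phenoxide of 11 being the only free nucleophile (every other hydroxyl is a benzyl ether and the acid is a benzyl ester) and on the existing aryl ester of 7 having its carbonyl flanked by 2-OBn and 6-CH3, which shields it from transesterification. The two ortho groups on 7 slow oxidative addition, so a wide-bite-angle ligand and a sealed vessel that keeps the stoichiometric CO in solution are used.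

Step 11
Reactants: 14 benzyl 4-({2-(benzyloxy)-4-[(2,4-bis(benzyloxy)-6-methylbenzoyl)oxy]-6-methylbenzoyl}oxy)-2-methoxy-6-methylbenzoate
Product: 15 4-({2-hydroxy-4-[(2,4-dihydroxy-6-methylbenzoyl)oxy]-6-methylbenzoyl}oxy)-2-methoxy-6-methylbenzoic acid (CNP0283563.0)
Conditions: H2 (1 atm), 10% Pd/C, EtOAc–THF, rt
Reagents that add atoms: none
Why: Catalytic hydrogenolysis of three aryl benzyl ethers and one benzyl ester; the two depside ester links are not benzylic and should be stable under these neutral conditions, and there is no stereocentre to disturb.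

**Compound list**
1 | orsellinic acid (2,4-dihydroxy-6-methylbenzoic acid) | Cc1cc(O)cc(O)c1C(=O)O | starting material
2 | benzyl 2,4-bis(benzyloxy)-6-methylbenzoate | Cc1cc(OCc2ccccc2)cc(OCc2ccccc2)c1C(=O)OCc1ccccc1 | intermediate
3 | 2,4-bis(benzyloxy)-6-methylbenzoic acid | Cc1cc(OCc2ccccc2)cc(OCc2ccccc2)c1C(=O)O | intermediate
4 | orcinol (5-methylbenzene-1,3-diol) | Cc1cc(O)cc(O)c1 | starting material
5 | 4-iodo-5-methylbenzene-1,3-diol | Cc1cc(O)cc(O)c1I | intermediate
6 | 3-hydroxy-4-iodo-5-methylphenyl 2,4-bis(benzyloxy)-6-methylbenzoate | Cc1cc(OC(=O)c2c(C)cc(OCc3ccccc3)cc2OCc2ccccc2)cc(O)c1I | intermediate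
7 | 3-(benzyloxy)-4-iodo-5-methylphenyl 2,4-bis(benzyloxy)-6-methylbenzoate | Cc1cc(OC(=O)c2c(C)cc(OCc3ccccc3)cc2OCc2ccccc2)cc(OCc2ccccc2)c1I | intermediate
8 | benzyl 2,4-dihydroxy-6-methylbenzoate | Cc1cc(O)cc(O)c1C(=O)OCc1ccccc1 | intermediate
9 | benzyl 4-(allyloxy)-2-hydroxy-6-methylbenzoate | C=CCOc1cc(C)c(C(=O)OCc2ccccc2)c(O)c1 | intermediate
10 | benzyl 4-(allyloxy)-2-methoxy-6-methylbenzoate | C=CCOc1cc(C)c(C(=O)OCc2ccccc2)c(OC)c1 | intermediate
11 | benzyl 4-hydroxy-2-methoxy-6-methylbenzoate | COc1cc(O)cc(C)c1C(=O)OCc1ccccc1 | intermediate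
12 | benzyl 4-(formyloxy)-2-methoxy-6-methylbenzoate | COc1cc(OC=O)cc(C)c1C(=O)OCc1ccccc1 | intermediate
13 | carbon monoxide | [C-]#[O+] | intermediate
14 | benzyl 4-({2-(benzyloxy)-4-[(2,4-bis(benzyloxy)-6-methylbenzoyl)oxy]-6-methylbenzoyl}oxy)-2-methoxy-6-methylbenzoate | COc1cc(OC(=O)c2c(C)cc(OC(=O)c3c(C)cc(OCc4ccccc4)cc3OCc3ccccc3)cc2OCc2ccccc2)cc(C)c1C(=O)OCc1ccccc1 | intermediate
15 | 4-({2-hydroxy-4-[(2,4-dihydroxy-6-methylbenzoyl)oxy]-6-methylbenzoyl}oxy)-2-methoxy-6-methylbenzoic acid (CNP0283563.0) | COc1cc(OC(=O)c2c(C)cc(OC(=O)c3c(C)cc(O)cc3O)cc2O)cc(C)c1C(=O)O | target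

**Count**
Total steps: 11. Longest linear sequence: 6 steps (6–7–8–9–10–11, or equally 1–2–4–5–10–11).

**Steps most likely to fail**

Step 10. Oxidative addition and CO insertion at the doubly ortho-substituted, electron-rich C–I bond may be slower than the base-induced decarbonylation of the formate, so that CO saturates palladium or is lost and the iodide is returned or reduced. The fallback sets out from 7 (with phenol 11 from step 8) and comes back at 14. Iodine–magnesium exchange on 7 with i-PrMgCl·LiCl in THF at −40 °C, which hindered esters tolerate, should give [2-(benzyloxy)-4-{[2,4-bis(benzyloxy)-6-methylbenzoyl]oxy}-6-methylphenyl]magnesium chloride F1. CO2 gas and acid work-up should then give 2-(benzyloxy)-4-{[2,4-bis(benzyloxy)-6-methylbenzoyl]oxy}-6-methylbenzoic acid F2. Steglich esterification of F2 with phenol 11 (DCC, DMAP, CH2Cl2) should give 14.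

Step 4. Acylation may occur at the hydroxyl next to iodine or at both hydroxyls. The fallback sets out from orcinol 4 (with acid 3) and comes back at 6. Monoacetylation of excess orcinol (Ac2O, pyridine) should give 3-hydroxy-5-methylphenyl acetate F3. NIS with catalytic TsOH in MeCN should iodinate para to the free hydroxyl, because the acetoxy oxygen is the weaker donor, to give 5-hydroxy-2-iodo-3-methylphenyl acetate F4. The only free hydroxyl of F4 is then esterified with 3 (DCC, DMAP) to 3-(acetyloxy)-4-iodo-5-methylphenyl 2,4-bis(benzyloxy)-6-methylbenzoate F5. NH3 in MeOH at 0 °C should cleave the unhindered acetate but not the 2,6-disubstituted benzoate, giving 6.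

Step 3. Iodination may also go to C-2 between the hydroxyls or proceed to the di-iodide. The fallback sets out from orcinol 4 and comes back at 5. Bis-silylation (TBSCl, imidazole, DMF) should give 1,3-bis[(tert-butyldimethylsilyl)oxy]-5-methylbenzene F6. NIS (1.0 equiv, MeCN) should then iodinate only the carbon between the methyl group and one silyloxy group, since the bulky silyl ethers block the carbon between the two oxygens and a second iodination, giving 1,5-bis[(tert-butyldimethylsilyl)oxy]-2-iodo-3-methylbenzene F7. TBAF in THF at 0 °C should give 5.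

**Further compounds**
F1 | step 10 | [2-(benzyloxy)-4-{[2,4-bis(benzyloxy)-6-methylbenzoyl]oxy}-6-methylphenyl]magnesium chloride | Cc1cc(OC(=O)c2c(C)cc(OCc3ccccc3)cc2OCc2ccccc2)cc(OCc2ccccc2)c1[Mg]Cl
F2 | step 10 | 2-(benzyloxy)-4-{[2,4-bis(benzyloxy)-6-methylbenzoyl]oxy}-6-methylbenzoic acid | Cc1cc(OC(=O)c2c(C)cc(OCc3ccccc3)cc2OCc2ccccc2)cc(OCc2ccccc2)c1C(=O)O
F3 | step 4 | 3-hydroxy-5-methylphenyl acetate | CC(=O)Oc1cc(C)cc(O)c1
F4 | step 4 | 5-hydroxy-2-iodo-3-methylphenyl acetate | CC(=O)Oc1cc(O)cc(C)c1I
F5 | step 4 | 3-(acetyloxy)-4-iodo-5-methylphenyl 2,4-bis(benzyloxy)-6-methylbenzoate | CC(=O)Oc1cc(OC(=O)c2c(C)cc(OCc3ccccc3)cc2OCc2ccccc2)cc(C)c1I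
F6 | step 3 | 1,3-bis[(tert-butyldimethylsilyl)oxy]-5-methylbenzene | Cc1cc(O[Si](C)(C)C(C)(C)C)cc(O[Si](C)(C)C(C)(C)C)c1
F7 | step 3 | 1,5-bis[(tert-butyldimethylsilyl)oxy]-2-iodo-3-methylbenzene | Cc1cc(O[Si](C)(C)C(C)(C)C)cc(O[Si](C)(C)C(C)(C)C)c1I
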